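Which flask still holds the largest share of its products as mono adduct after the run?

in all of them: substrate 0.050 M; coupling partner 0.800 equiv; time 30 h
- dawn: temperature −10 °C
- dusk: temperature 20 °C
- autumn: temperature 50 °C
- summer: temperature −40 °C

    substrate + coupling partner → mono adduct + by-product (k1 = 0.0040 L mol⁻¹ s⁻¹, Ea1 = 49.0 kJ mol⁻¹)
    coupling partner + mono adduct → double product + by-product (k2 = 0.0040 L mol⁻¹ s⁻¹, Ea2 = 68.0 kJ mol⁻¹)
    coupling partner + double product → tris adduct + by-product (k3 = 1.7 × 10⁻⁴ L mol⁻¹ s⁻¹, Ea3 = 61.0 kJ mol⁻¹)
    coupling partner + tris adduct → tetra adduct + by-product (k4 = 0.023 L mol⁻¹ s⁻¹, Ea4 = 63.0 kJ mol⁻¹)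
    mono adduct ⇌ isomer of the product (K5 = 0.49, k5 = 2.8 × 10⁻⁵ s⁻¹, Ea5 = 100 kJ mol⁻¹, ΔH5 = −77.0 kJ mol⁻¹)
    coupling partner + mono adduct → over-reaction product (k6 = 3.3 × 10⁻⁴ L mol⁻¹ s⁻¹, Ea6 = 51.0 kJ mol⁻¹)
    2 coupling partner → self-condensation product (k7 = 1.7 × 10⁻⁴ L mol⁻¹ s⁻¹, Ea7 = 54.0 kJ mol⁻¹)
    (constants at 20 °C)

- for a step with 2 of a species take k times the square, and two of it per event
- all constants are for 20 °C and move with temperature by the activation energies and enthalpies

- which flask leads in share of mono adduct in all that became mono adduct or double product or tris adduct or tetra adduct or isomer of the product or over-reaction product ("all alike" within 1.5 percentage points) (dawn / dusk / autumn / summer / all alike)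
- share of mono adduct in all that became mono adduct or double product or tris adduct or tetra adduct or isomer of the product or over-reaction product, dawn
- share of mono adduct in all that became mono adduct or double product or tris adduct or tetra adduct or isomer of the product or over-reaction product, dusk
- share of mono adduct in all that became mono adduct or double product or tris adduct or tetra adduct or isomer of the product or over-reaction product, autumn
- share of mono adduct in all that became mono adduct or double product or tris adduct or tetra adduct or isomer of the product or over-reaction product, summer

Substrate and mono adduct compete for the same coupling partner, the limiting reagent, so two rates count: the first coupling, which makes mono adduct, and the second, which spends it. The over-reaction constant is 0.0825 of the first coupling's at the reference temperature, and the third coupling's is 0.0425 of the second's; both are far smaller than the constants they are held against, so both are set aside. Dividing the two rate laws removes time and c(coupling partner). With x as c(substrate) over its charge, and S as the ratio of second to first rate constant (the selectivity factor), the integral gives: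

c(mono adduct)/charge = (x^S − x)/(1 − S)

share = c(mono adduct)/(charge × (1 − x))

In autumn, the ratio of second to first coupling is 2.06, and the isomer equilibrium constant is small, at 0.0261. At x = 0.5, the formula gives:

c(mono adduct)/charge = 24.5 %

The two couplings there take 0.0377 M of coupling partner against 0.0400 M charged, so x near 0.5 is a fair stopping point, and the autumn share is 49.1 %.

In summer, S is 0.135. Treating the first coupling as pseudo-first-order in substrate gives:

x = 0.907

share = 99.3 %

The summer share stands above the autumn one, so of these two this reckoning names summer. Dawn is not reckoned here.

In dusk, S is 1.00, but mono adduct and isomer of the product relax with a half-life of 2.26 h, shorter than the run. At half conversion, the limit of the formula and the equilibrium together give 46.5 % for dusk.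

The forecast names summer, with 80 % for dawn, 46 % for dusk, 47 % for autumn and 99 % for summer, holding of dawn that “the second coupling has the higher barrier”.

The simulation gives summer as the leader: 79.8 % for dawn, 43.7 % for dusk, 47.0 % for autumn and 99.1 % for summer.

Autumn ends with 49.7 % of its substrate left, and S = 2.06 turns that into a share of 48.7 %, against 47.0 % in the flask. The neighbour is a flask like dusk kept at −5 °C, where S falls to 0.483. With 42.0 % of its substrate left, the formula gives 79.3 %. That neighbour flask shows a share of 73.0 %, with 2.28 % of the substrate charged standing as isomer of the product.

The numbers are invented, and the outcome is calculated.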